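All runs come from a simulation with made-up constants.

At 60.0 h the north-east flask holds 54.8% target, and counted as turnovers that reading gives the number on which this reckoning of the new flasks rests.

| flask | substrate | gas | precatalyst | temperature | remark | time |
|---|---|---|---|---|---|---|
| south-west | 0.30 M | 51 mM (held) | 4.3 mM | 4 °C | run made earlier |  |
| north-east | 0.30 M | 51 mM (held) | 6.5 mM | 12 °C | run made earlier |  |
| Tuesday's | 0.30 M | 51 mM (held) | 8.7 mM | 15 °C |  | 50 h |
| Wednesday's | 0.30 M | 51 mM (held) | 8.7 mM | 0 °C |  | 50 h |
| Saturday's | 0.30 M | 51 mM (held) | 8.7 mM |  | at 0 °C until 10 h, from then on at 15 °C | 50 h |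

- south-west (time / h: target / %): 20.0: 1.6; 40.0: 7.7; 72.0: 21.6; 96.0: 35.2
- north-east (time / h: target / %): 5.00: 0; 15.0: 4.5; 30.0: 18.3; 40.0: 30.4; 60.0: 54.8

(scatter of a reading: 0.3 percentage points)

- at the start none of the gas is in solution

- which flask leads in amount of target, in percent of the substrate charged ("all alike" within 1.5 percentage points) (Tuesday's / Wednesday's / Saturday's / all alike)
- how much target is there at the end, in percent of the substrate charged: Tuesday's
- how much target is there at the end, in percent of the substrate charged: Wednesday's
- how much target is there at the end, in percent of the substrate charged: Saturday's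

Take L, the logarithm of substrate charged over substrate left, and multiply it by substrate charged per precatalyst charged to count turnovers; the time divided by the square root of that count I call the turnover clock. A constant clock means that turnovers pile up as the square of time, as they do on a catalyst that grows steadily out of its precatalyst, and the clock then reads the time of the first turnover on that count.

south-west, 96.0 h: 17.4 h
north-east, 30.0 h: 9.82 h
north-east, 60.0 h: 9.91 h
at 15 °C: 8.02 h
at 0 °C: 23.2 h

The last line, the clock carried geometrically down to the cold flask, serves Wednesday's, and the line before it serves Tuesday's.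

The ladder then reads as follows. The first rung is the induction period: north-east reads 0% at 5.00 h where its clock gives 0.550%, with a scatter of 0.3 percentage points, so I neglect the lag. Next comes the time for L to reach one, 47.1 h in Tuesday's, so that flask passes it before the end, whereas Wednesday's needs 136 h, so it stays near its start. The last rung is the growth of catalyst, which north-east shows no sign of ending by 60.0 h, for its clock reads 9.91 h there against 9.82 h at 30.0 h.

Tuesday's: 1.13, so 67.6%
Wednesday's: 0.135, so 12.7%
Saturday's, counted from the change: 0.722, so 51.4%

The Saturday figure is my low edge, since it banks no catalyst in the cold hours.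

The forecast, from the same growth with the square of time, puts Tuesday's first: 67% (60% to 73%), then 57% (50% to 64%) for Saturday's, and 12% (9% to 15%) for Wednesday's. It adds banked catalyst to Saturday's, so it stands above my edge, and of that addition it says “This split is unresolved.”

The flasks give 63.7% for Tuesday's, 11.4% for Wednesday's and 55.9% for Saturday's, so Tuesday's leads.

    partner + free catalyst ⇌ catalyst intermediate A (K = 18.0 /M, k = 75.0 /M/h, Ea = 39.0 kJ/mol, ΔH = −37.0 kJ/mol)
    substrate + catalyst intermediate A ⇌ catalyst intermediate B (K = 33.0 /M, k = 11.0 /M/h, Ea = 65.0 kJ/mol, ΔH = 2.00 kJ/mol)
    catalyst intermediate B → free catalyst + target (k = 1.90 /h, Ea = 92.0 kJ/mol)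
    gas ⇌ partner, rate k4*(csat - [partner]) (kL = 0.330 /h)
    partner + precatalyst → free catalyst + spent reagent (k = 0.130 /M/h, Ea = 56.0 kJ/mol)
    (constants at 0 °C)

In Wednesday's, catalyst intermediate A has a half-life of 0.21 h at 5.33 h by its forward step with substrate alone, far shorter than the 50 h after which 74.2% of the catalyst charged still stands as precatalyst. Wednesday's own clock comes to 24.5 h, longer than the 23.2 h reckoned, and that reckoned clock, carried to a neighbour of Wednesday's charged with 0.022 M precatalyst, gives 29.0%, where that flask stands at 25.7%.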